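**Retrosynthetic overview**

- 13 ⇒ 10: the C5–O bond is cut last. C5 is the only allylic CH2 of ring A (C2 is quaternary), so a suprafacial SeO2 hydroxylation can place OH on the pseudoaxial position cis to ring B.
- 10 ⇒ 6: C5'–Br and C4'–Cl are cut together. They come from anti bromochlorination of the C4'=C5' alkene of ring B by a vanadium bromoperoxidase.
- 6 ⇒ 1: the O1–C2 bond of ring A comes from 6-endo selenoetherification of the side-chain alkene of (−)-α-bisabolol, and C3=C4 from selenoxide elimination.
- Structural basis: the fifteen carbons, the C6–O bond and the C6 and C1' stereocentres of the target are those of (−)-α-bisabolol, and its ring B alkene C4'=C5' lies where Br (C5') and Cl (C4') are needed.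
- Ring order: ring B is taken intact from the terpene, ring A is closed in step 1, and no ring is formed afterwards.

Key step: step 3

Remark on the chemistry: ring A is numbered O1, C2 (CMe2), C3=C4, C5, C6 and ring B C1'–C6' with C1' on C6 and the methyl on C4'; in these locants the target is (5R,6R,1'S,4'S,5'S), with Br, Cl and the C6 substituent all equatorial on ring B and the C5 hydroxyl cis to ring B and trans to the C6 methyl.

**Route**

Step 1
Reactants: 1 (−)-α-bisabolol; 2 phenylselenenyl chloride
Product: 4 (3R,6S)-3-(phenylselanyl)tetrahydropyran selenide, via seleniranium ion 3 (not isolated)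
Conditions: PhSeCl (1.05 equiv), CH2Cl2, −78 °C to 0 °C; aq NaHCO3
Reagents that add atoms: phenylselenenyl chloride (compound 2), Cl[Se]c1ccccc1
Why: Phenylselenoetherification: the seleniranium ion of the side-chain alkene is opened anti by the tertiary hydroxyl at the more substituted carbon C2 in the 6-endo mode through a chair with ring B equatorial, so SePh at C3 should end up equatorial and trans to ring B (this centre is removed in step 2), while the C6 and C1' centres of 1 are untouched and the ring B alkene, which adds PhSeCl only reversibly, cannot be captured by the hydroxyl without a boat-like bicyclic transition state.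

Step 2
Reactants: 4 selenide
Product: 6 (6S,1'S)-dihydropyran diene, via selenoxide 5 (not isolated)
Conditions: mCPBA (1.05 equiv), CH2Cl2, −78 °C; then iPr2NH (3 equiv), warm to 40 °C
Reagents that add atoms: none
Why: Selenoxide syn-elimination: oxidation at −78 °C touches only selenium, and the selenoxide finds a syn hydrogen only on C4 because C2 is quaternary, so the C3=C4 alkene should form regiospecifically while the amine intercepts benzeneselenenic acid before it can add back to an alkene.

Step 3
Reactants: 6 dihydropyran diene; 7 potassium bromide; 8 potassium chloride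
Product: 10 (6S,1'S,4'S,5'S)-bromochloride, via bromonium ion 9 (not isolated)
Conditions: vanadium bromoperoxidase (algal or bacterial enzyme chosen by screening and engineering), Na3VO4 (0.1 mM), KBr (1.5 equiv), KCl (3 M), H2O2 (1.2 equiv, slow addition), MES buffer pH 6.0–tBuOH 3:1, 25 °C
Reagents that add atoms: potassium bromide (compound 7), [K+].[Br-]; potassium chloride (compound 8), [K+].[Cl-]
Why: Proposed new method: the peroxo form of the pentavalent vanadate cofactor oxidises bromide to a bound hypobromite equivalent that hands Br+ to the trisubstituted C4'=C5' alkene on the face cis to the C6 substituent, and chloride, held at 3 M so that it outcompetes water, opens bromonium ion 9 anti at the tertiary carbon C4', which gives equatorial C5'–Br and equatorial C4'–Cl. The closest known reaction types are the bromohydrin formations and bromonium-initiated cyclisations of terpene alkenes by vanadium bromoperoxidases and the chemical bromochlorination of alkenes by Br+/Cl− pairs; capture of an enzyme-generated bromonium ion by external chloride under facial control is not established. No ring is closed. C5' (S) is set by the face of bromonium transfer, which only the active site can dictate, and C4' (S) follows from it by anti opening at the carbon that carries more positive charge. The step needs chemoselectivity for C4'=C5' over C3=C4, which the substrate secures (an electron-rich trisubstituted alkene against a cis-disubstituted one flanked by quaternary C2 and deactivated by the allylic oxygen), and Markovnikov regioselectivity, which the C4' methyl secures. It also needs the face that the substrate itself disfavours, since free Br+/Cl− reagents end in trans-diaxial opening from the opposite face, so this selectivity has to be found in the enzyme panel.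

Step 4
Reactants: 10 bromochloride
Product: 13 target (5R,6R,1'S,4'S,5'S)-allylic alcohol, via allylic seleninic acid 11 (not isolated), via divalent selenium ester 12 (not isolated)
Conditions: SeO2 (0.5 equiv), tBuOOH (2 equiv, in decane), salicylic acid (0.1 equiv), CH2Cl2, 25–40 °C; aq NaHCO3
Reagents that add atoms: selenium dioxide, O=[Se]=O; tert-butyl hydroperoxide, CC(C)(C)OO
Why: Selenium dioxide allylic hydroxylation in the Sharpless SeO2/tBuOOH form (ene reaction, then [2,3]-sigmatropic shift): C5 carries the only allylic hydrogens, so oxygen can arrive only at C5 with the alkene returning to C3=C4, and because both pericyclic events are suprafacial the oxygen should replace the pseudoaxial C5–H of the half-chair that has ring B equatorial and the C6 and C2 methyl groups axial on the opposite face, which places OH cis to ring B and trans to the C6 methyl, the (5R) configuration of the target.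

**Compound list**

1 | (−)-α-bisabolol, (2S)-6-methyl-2-[(1S)-4-methylcyclohex-3-en-1-yl]hept-5-en-2-ol | CC(C)=CCC[C@@](C)([C@H]1CCC(C)=CC1)O | starting material
2 | phenylselenenyl chloride | Cl[Se]c1ccccc1 | starting material
3 | seleniranium ion of 1 (Se-phenyl, bridging side-chain C2 and C3, C3 R, free C6 hydroxyl; not isolated) | CC1(C)[Se+](c2ccccc2)[C@@H]1CC[C@](C)(O)[C@H]3CCC(C)=CC3 | intermediate
4 | (3R,6S)-2,2,6-trimethyl-6-[(1S)-4-methylcyclohex-3-en-1-yl]-3-(phenylselanyl)tetrahydro-2H-pyran (SePh equatorial, trans to ring B) | CC1(C)[C@H]([Se]c2ccccc2)CC[C@@](C)([C@H]3CCC(C)=CC3)O1 | intermediate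
5 | selenoxide of 4 (Se-oxide, both configurations at selenium; not isolated) | CC1(C)[C@H]([Se](=O)c2ccccc2)CC[C@@](C)([C@H]3CCC(C)=CC3)O1 | intermediate
6 | (6S)-2,2,6-trimethyl-6-[(1S)-4-methylcyclohex-3-en-1-yl]-5,6-dihydro-2H-pyran | CC1(C)C=CC[C@@](C)([C@H]2CCC(C)=CC2)O1 | intermediate
7 | potassium bromide | [K+].[Br-] | starting material
8 | potassium chloride | [K+].[Cl-] | starting material
9 | bromonium ion of 6 (bromine bridging C4' and C5' on the face cis to the C6 substituent at C1'; not isolated) | CC1(C)C=CC[C@@](C)([C@H]2CC[C@@]3(C)[Br+][C@H]3C2)O1 | intermediate
10 | (6S)-6-[(1S,3S,4S)-3-bromo-4-chloro-4-methylcyclohexyl]-2,2,6-trimethyl-5,6-dihydro-2H-pyran (Br, Cl and the C1' substituent all equatorial) | CC1(C)C=CC[C@@](C)([C@H]2CC[C@](C)(Cl)[C@@H](Br)C2)O1 | intermediate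
11 | allylic seleninic acid (Se(O)OH on C3, 3S, cis to ring B; alkene shifted to C4=C5; not isolated) | CC1(C)[C@@H]([Se](=O)O)C=C[C@@](C)([C@H]2CC[C@](C)(Cl)[C@@H](Br)C2)O1 | intermediate
12 | divalent selenium ester of 13 (C5–O–Se–OH, oxygen cis to ring B; not isolated) | CC1(C)C=C[C@@H](O[Se]O)[C@@](C)([C@H]2CC[C@](C)(Cl)[C@@H](Br)C2)O1 | intermediate
13 | (5R,6R)-6-[(1S,3S,4S)-3-bromo-4-chloro-4-methylcyclohexyl]-2,2,6-trimethyl-5,6-dihydro-2H-pyran-5-ol | CC1(C)C=C[C@@H](O)[C@@](C)([C@H]2CC[C@](C)(Cl)[C@@H](Br)C2)O1 | target

**Step count**

Total step count: 4. Longest linear sequence: 4 steps (1 → 4 → 6 → 10 → 13).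

**Steps most likely to fail**

Step 3 (proposed new method). Bromonium transfer may occur through freely diffusing hypobromite without facial control, so that the substrate-preferred trans-diaxial opening on the other face takes over, or water may capture the ion in place of chloride. The fallback uses known chemistry, sets out from 6 and comes back at 10.
- mCPBA (1 equiv, NaHCO3, CH2Cl2, 0 °C) epoxidises the C4'=C5' alkene on both faces. The isomer needed is the epoxide with oxygen trans to the C1' substituent F1; the mixture can be carried on.
- Dilute aqueous HBr in Et2O at −10 °C should open F1 faster than its diastereomer, at tertiary C4' with inversion, because Markovnikov and trans-diaxial opening agree for this face. This gives the diaxial tertiary bromide–secondary alcohol F2 (4'-Br cis, 5'-OH trans to the C1' substituent), which is separated from the constitutionally different bromohydrin of the other epoxide.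
- Appel-type activation of the axial hydroxyl (PPh3, N-chlorosuccinimide, CH2Cl2, 0 °C) lets the antiperiplanar bromine displace it. The ion formed is the bromonium ion on the face cis to the C1' substituent. Chloride attack at C4' gives 10 directly; attack at C5' gives the trans-diaxial 4'-bromo-5'-chloro regioisomer F3.
- Warming F3 in chlorobenzene should convert it into 10 by the diaxial-to-diequatorial rearrangement of vicinal dihalides, in which the two halogens change places. The split between 10 and F3 and the position of that equilibrium cannot be guaranteed.

Step 4. The ene reaction may be slow at the hindered, oxygen-deactivated cis-disubstituted alkene, over-oxidation to the enone may set in, or facial control may be lost through the minor half-chair. The fallback sets out from 10 and comes back at 13.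
- Radical allylic oxidation with Rh2(cap)4 (dirhodium tetracaprolactamate, 1 mol%), tBuOOH and K2CO3 in CH2Cl2 gives the C5 enone F4. The isomer from capture of the allyl radical at C3 would have to be removed.
- NaBH4 with CeCl3·7H2O in MeOH at −78 °C should deliver hydride axially, anti to the pseudoaxial C6 methyl, to the C5-epimeric alcohol F5 (OH trans to ring B). This is why a direct oxidation–reduction sequence is not the main route.
- Mitsunobu inversion (4-nitrobenzoic acid, PPh3, DIAD, THF) through attack on the open face gives the 4-nitrobenzoate F6, and K2CO3 in MeOH releases 13.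

Step 1. Closure may go in the 5-exo mode to a tetrahydrofuran, or selenium may engage the ring B alkene with transannular capture by the hydroxyl. The fallback sets out from 1 and comes back at 6, bypassing 4 and 5.
- N-Iodosuccinimide in CH2Cl2 at 0 °C forms a more open iodonium ion with stronger Markovnikov bias. It should close to the (3R,6S)-3-iodo tetrahydropyran F7 (iodine equatorial, trans to ring B).
- DBU in toluene at 90 °C then effects anti elimination through the chair with axial iodine toward C4, the only carbon with β-hydrogens.

**Further compounds**

F1 | step 3 | 4',5'-epoxide of 6 with oxygen trans to the C1' substituent | CC1(C)C=CC[C@@](C)([C@H]2CC[C@]3(C)O[C@@H]3C2)O1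
F2 | step 3 | trans-diaxial bromohydrin, 4'-Br (tertiary, cis to the C1' substituent) and 5'-OH (trans) | CC1(C)C=CC[C@@](C)([C@H]2CC[C@@](C)(Br)[C@H](O)C2)O1
F3 | step 3 | trans-diaxial 4'-bromo-5'-chloro regioisomer of 10 (Br cis, Cl trans to the C1' substituent) | CC1(C)C=CC[C@@](C)([C@H]2CC[C@@](C)(Br)[C@H](Cl)C2)O1
F4 | step 4 | C5 enone of 10, (6R)-6-[(1S,3S,4S)-3-bromo-4-chloro-4-methylcyclohexyl]-2,2,6-trimethyl-2H-pyran-5(6H)-one | CC1(C)C=CC(=O)[C@@](C)([C@H]2CC[C@](C)(Cl)[C@@H](Br)C2)O1
F5 | step 4 | C5 epimer of 13, (5S), OH trans to ring B | CC1(C)C=C[C@H](O)[C@@](C)([C@H]2CC[C@](C)(Cl)[C@@H](Br)C2)O1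
F6 | step 4 | 4-nitrobenzoate of 13, (5R) | CC1(C)C=C[C@@H](OC(=O)c2ccc(cc2)[N+](=O)[O-])[C@@](C)([C@H]3CC[C@](C)(Cl)[C@@H](Br)C3)O1
F7 | step 1 | (3R,6S)-3-iodo-2,2,6-trimethyl-6-[(1S)-4-methylcyclohex-3-en-1-yl]tetrahydro-2H-pyran | CC1(C)[C@H](I)CC[C@@](C)([C@H]3CCC(C)=CC3)O1
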